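**Remarks on the chemistry.** Atom labels: the side chain is C1–C5 (C3 is the carbinol carbon), the ring carbons are C6–C19, C20 is the hydroxymethyl carbon on C6 and C21 the hydroxymethyl carbon on C15. Assumption: compound 39 is carried on as the C17 epimer mixture that the allylation delivers. Its SMILES shows one epimer, and both give the same enolate 40.

## Analysis of the target

The target 48 is a tetracyclic N-methyl amino triol built from cyclopentene ring A (C10–C14, alkene C10=C11), cyclopentane ring B (C11, C12, C15, C16, C17), cycloheptene ring C (C6–C11 and C17) and piperidine ring D (C6, C7, C19, N, C18, C17). Rings C and D together form an 8-azabicyclo[4.3.1]decene with bridgeheads C7 and C17 and C6 as the one-carbon bridge, and C11 belongs to all three carbocycles. There are six stereocentres: the remote (S)-carbinol C3, the vicinal quaternary carbons C6 and C17, the bridgehead C7, the allylic ring-fusion carbon C12, and C15. On ring D the C8 branch of C7, the C11 branch of C17 and C20 share one face and the side chain takes the other; on ring B the hydrogens on C12 and C15 are cis, so C21 sits on the crowded face turned towards rings A and C. The functional groups (tertiary amine, three alcohols, a tetrasubstituted alkene) are robust, so the difficulty is skeletal: two adjacent quaternary centres, a bridged seven-membered ring, a contra-thermodynamic C15 and a side-chain stereocentre that the core cannot control. The strategy rests on C17, a bridgehead bonded to the sp2 carbon C11 and to C18, the carbon next to nitrogen. With C18 as a lactam carbonyl, C17 is the only enolisable carbon of a piperidinone and C11 is a vinyl bromide carbon, so ring C can be closed by a palladium-catalysed enolate alkenylation.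

## Retrosynthetic reasoning

**Late functional-group changes.** The two methoxymethyl ethers of 47 are removed last, and the amine of 47 is traced to lactam 46. C18 is kept as a carbonyl until the end because it is what makes C17 nucleophilic.

**C15–C21 oxidation level.** Alcohol 46 is traced to the exocyclic alkene 44. Hydroboration puts hydrogen on C15 from the open face of ring B, which pushes C21 to the crowded face that the target requires. An enolate-type C15 would tend to give the other epimer.

**Ring B (C12–C15).** This bond is cut to the allylic acetate 43, whose C17 allyl group supplies C16, C15 and C21. A palladium-ene closure forms C12–C15 anti to the departing acetate, so C12 is set stereospecifically from the (S)-carbinol of 42 and the exocyclic alkene needed for C21 appears in the same step.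

**Ring C (C11–C17), the key disconnection.** Bridged lactam 41 is cut between the enolate carbon C17 and the alkenyl carbon C11 to give the monocyclic bromide 39. This cut removes the seven-membered ring, the bridged bicycle and the second quaternary centre at once. The stereochemical outcome is fixed by the C6/C7 relationship already present.

**C17–C16.** The allyl group of 39 comes from lactam 36 and allyl bromide 37 by enolate alkylation. It is placed after the cross-coupling so that only one terminal alkene is present during hydroboration.

**C9–C10.** Lactam 36 is cut between the sp3 carbon C9 and the ring A carbon C10 into vinyl lactam 29 and iodide 34. This separates an enantiopure ring A piece (C12 set by reagent control, 30 → 34) from an enantiopure lactam. It also avoids alkylating C7 with a homoallylic halide that can eliminate, and it avoids any desymmetrisation that would have to tell the CH2O arm on C6 from the CH2CH2 arm.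

**Ring D (N–C19 and N–C18).** Lactam 29 comes from alcohol 28, which arises when the secondary amine 27 opens its own γ-lactone. The nitrogen and its methyl group are brought in as sulfonamide 25 by substitution at C19 of hydroxy lactone 24. Tying C20 to C18 as a lactone differentiates the two primary alcohols and activates C18 for amide formation.

**C20 oxidation level.** Hydroxy lactone 24 comes from lactone 21 by cleaving the allyl ester to carboxylate 22 and reducing the ring carbonyl C20. The liberated C20 hydroxyl then closes the new lactone on C18.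

**C6 (C6–C17 and C6–C5).** The quaternary centre of 21 is built on the five-membered lactone 16 by two enolate alkylations, first with iodide 6, then with allyl bromoacetate 19. In a γ-butyrolactone the second electrophile enters anti to the C7 substituent. This places C17 trans and the side chain cis to the vinyl group, which is the C6/C7 relationship of the target.

**C7.** Lactone 16 is traced through imide 14 to acyl oxazolidinone 11, tert-butyl bromoacetate 12, acid 7 and auxiliary 8. An auxiliary-controlled alkylation sets C7 with its vinyl group (C8=C9), the handle for the later coupling.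

**Side chain.** Iodide 6 comes from (S)-1,2-epoxybutane 1 by one-carbon extension at the unsubstituted epoxide carbon (1 → 2 → 3 → 5 → 6), so C3 is bought, not made.

## Alternatives that were turned down

**Alternative 1:** The disconnection removes rings A and B together, cutting C11–C12, C13–C14 and C14–C10 back to an alkyne (C10≡C11), a vinyl group (C12=C13) and carbon monoxide held on a bridging lactone. The forward step is a Pauson–Khand reaction with Co2(CO)8 and an amine N-oxide, giving the lactone-bridged bicyclooctenone A1.
- For: three C–C bonds and two rings form in one step, the rigid lactone fixes C12 against C15 and C17, and C17 is already quaternary. On that last point it is stronger than the chosen route, which must force a hindered coupling at C17.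
- Against: A1 contains neither ring C nor ring D. The C14 ketone must be removed without moving the C10=C11 alkene. C6 is only a CH2O arm that must still become a quaternary stereocentre next to C17, with C7 set relative to it and a nitrile chain closed onto it.
- Comparison: each of those tasks costs several steps and none has a controlling element. The chosen route sets C6/C7 first by lactone enolate chemistry and then needs only two palladium ring closures.

**Alternative 2:** Ring B is made by contraction, with C15–C16 formed by a 1,2-shift in a six-membered α-diazo ketone. Photolysis in methanol triggers the Wolff rearrangement and traps the ketene as the methyl ester A2.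
- For: C21 arrives at the ester level, and because A2 carries an N-carbomethoxy group one LiAlH4 reduction would give the N-methyl group and the C21 alcohol together. That is more economical at the very end than hydroboration followed by a separate lactam reduction.
- Against: it is an end-game device. The homologous tetracycle, with both quaternary centres, ring C and ring D, must already exist, so the hard bonds are only moved to an earlier, longer sequence. Diazo transfer must choose the methylene next to C12 over the one at C16. The ester at C15 is epimerisable and its stable orientation is probably not the target's.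
- Comparison: the chosen route reaches the same C15 configuration under kinetic control and addresses the skeleton directly.

**Alternative 3:** Rings A and C are built on a preformed ring B. C10–C11 and C8–C9 form in an intramolecular enone–alkyne [2+2] photocycloaddition, and cleavage of C8–C11 with BF3·OEt2 or heat opens the cyclobutene to the cycloheptadienone A3.
- For: no organometallic step is needed, C17 is quaternary from the start, and C12 and C15 are set early on a small bicycle. On these points it is as strong as or stronger than the chosen plan.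
- Against: A3 lacks ring D and both C6 substituents. C6 is a methylene that must be alkylated twice next to quaternary C17 with control over which group ends cis to C8. The C7 ketone needs a one-carbon homologation with stereocontrol. The C8=C9 alkene must be reduced beside C10=C11. The regiochemistry of the photocycloaddition and the strained intermediate add further risk.
- Comparison: most of the work would come after the key step, whereas the chosen route finishes in six steps after its key step.

Key step: step 21

## Route

**Step 1**
Reactants: 1 (S)-1,2-epoxybutane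
Product: 2 (S)-hex-5-en-3-ol
Conditions: CH2=CHMgBr, CuI (10 mol%), THF, −30 → 0 °C
Reagents that add atoms: vinylmagnesium bromide, C=C[Mg]Br
Why: Copper-catalysed Grignard opening of a terminal epoxide occurs at the unsubstituted carbon, so the C3 stereocentre of 1 is untouched.

**Step 2**
Reactants: 2 (S)-hex-5-en-3-ol
Product: 3 (S)-4-(methoxymethoxy)hex-1-ene
Conditions: MOMCl, i-Pr2NEt, CH2Cl2, 0 °C → rt
Reagents that add atoms: chloromethyl methyl ether, COCCl
Why: Standard acetal protection of a secondary alcohol (O-alkylation with an α-chloro ether); the ether survives every base, hydride and palladium step up to the last one.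

**Step 3**
Reactants: 3 (S)-4-(methoxymethoxy)hex-1-ene
Product: 5 (S)-3-(methoxymethoxy)pentan-1-ol, via ozonide 4 (not isolated)
Conditions: O3, CH2Cl2, −78 °C; then NaBH4, EtOH, −78 °C → rt
Reagents that add atoms: ozone, [O-][O+]=O
Why: Ozonolysis with reductive work-up removes the terminal carbon and leaves C5 as a primary alcohol; the acetal is inert.

**Step 4**
Reactants: 5 (S)-3-(methoxymethoxy)pentan-1-ol
Product: 6 (S)-1-iodo-3-(methoxymethoxy)pentane
Conditions: I2, PPh3, imidazole, CH2Cl2, 0 °C → rt
Reagents that add atoms: iodine, II
Why: Appel-type iodination of a primary alcohol through the alkoxyphosphonium salt; imidazole keeps the medium non-acidic for the acetal.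

**Step 5**
Reactants: 7 but-3-enoic acid; 8 (S)-4-benzyloxazolidin-2-one
Product: 11 (S)-4-benzyl-3-(but-3-enoyl)oxazolidin-2-one, via mixed pivalic anhydride 9 (not isolated), via lithium oxazolidinide 10 (not isolated)
Conditions: 7, t-BuCOCl, Et3N, THF, −78 → 0 °C; 8, n-BuLi, THF, −78 °C; combine, −78 → 0 °C
Reagents that add atoms: none
Why: N-Acylation of the lithiated auxiliary with a mixed anhydride; the low temperature and absence of free amine at the acylation stage keep the β,γ-alkene out of conjugation.

**Step 6**
Reactants: 11 (S)-4-benzyl-3-(but-3-enoyl)oxazolidin-2-one; 12 tert-butyl bromoacetate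
Product: 14 tert-butyl (S)-3-[(S)-4-benzyl-2-oxooxazolidine-3-carbonyl]pent-4-enoate, via sodium enolate 13 (not isolated)
Conditions: NaN(SiMe3)2, THF, −78 °C; then 12, −78 → −50 °C
Reagents that add atoms: none
Why: Evans asymmetric alkylation: the chelated (Z)-enolate is attacked at its α-carbon from the face away from the benzyl group, which sets C7 with its vinyl group (C8=C9). The minor diastereomer is removable at this stage.

**Step 7**
Reactants: 14 tert-butyl (S)-3-[(S)-4-benzyl-2-oxooxazolidine-3-carbonyl]pent-4-enoate
Product: 16 (S)-4-vinyldihydrofuran-2(3H)-one, via hydroxy ester 15 (not isolated)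
Conditions: LiBH4, MeOH (1 equiv), THF, 0 °C; then TsOH·H2O (cat.), CH2Cl2, rt
Reagents that add atoms: none
Why: Reductive removal of the auxiliary (the imide carbonyl is far more electrophilic than the tert-butyl ester), then acid-catalysed lactonisation of the γ-hydroxy ester. C7 is no longer α to a carbonyl and cannot epimerise.

**Step 8**
Reactants: 16 (S)-4-vinyldihydrofuran-2(3H)-one; 6 (S)-1-iodo-3-(methoxymethoxy)pentane
Product: 18 (3R,4R)-3-[(S)-3-(methoxymethoxy)pentyl]-4-vinyldihydrofuran-2(3H)-one, via lithium enolate 17 (not isolated)
Conditions: LiN(i-Pr)2, THF, −78 °C; then 6, DMPU, −78 → −30 °C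
Reagents that add atoms: none
Why: Lactone enolate alkylation with a primary iodide, expected mainly trans to the vinyl group. The C6 configuration is irrelevant here because C6 is enolised again in step 9.

**Step 9**
Reactants: 18 (3R,4R)-3-[(S)-3-(methoxymethoxy)pentyl]-4-vinyldihydrofuran-2(3H)-one; 19 allyl bromoacetate
Product: 21 allyl 2-[(3R,4R)-3-[(S)-3-(methoxymethoxy)pentyl]-2-oxo-4-vinyltetrahydrofuran-3-yl]acetate, via lithium enolate 20 (not isolated)
Conditions: LiN(i-Pr)2, THF, −78 °C; then 19, DMPU, −78 → −40 °C
Reagents that add atoms: none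
Why: Second enolate alkylation of a β-substituted γ-butyrolactone: the reactive α-halo ester approaches the planar enolate anti to the C7 vinyl group. This creates the quaternary centre C6 with C17 trans and the side chain cis to C8, as the target requires.

**Step 10**
Reactants: 21 allyl 2-[(3R,4R)-3-[(S)-3-(methoxymethoxy)pentyl]-2-oxo-4-vinyltetrahydrofuran-3-yl]acetate
Product: 22 potassium 2-[(3R,4R)-3-[(S)-3-(methoxymethoxy)pentyl]-2-oxo-4-vinyltetrahydrofuran-3-yl]acetate
Conditions: Pd(PPh3)4 (2 mol%), potassium 2-ethylhexanoate, EtOAc, rt
Reagents that add atoms: potassium 2-ethylhexanoate, CCCCC(CC)C(=O)[O-].[K+]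
Why: Palladium-catalysed allyl transfer (Tsuji–Trost deallylation) frees the C18 carboxylate under neutral conditions that leave the hindered lactone, the acetal and the vinyl group alone.

**Step 11**
Reactants: 22 potassium 2-[(3R,4R)-3-[(S)-3-(methoxymethoxy)pentyl]-2-oxo-4-vinyltetrahydrofuran-3-yl]acetate
Product: 24 (R)-4-[(R)-1-hydroxybut-3-en-2-yl]-4-[(S)-3-(methoxymethoxy)pentyl]dihydrofuran-2(3H)-one, via dihydroxy acid 23 (not isolated)
Conditions: LiBH4, THF, 0 °C → rt; then 1 M HCl to pH 3, rt
Reagents that add atoms: none
Why: LiBH4 reduces the lactone but not the carboxylate. On acidification the neopentyl C20 hydroxyl closes the five-membered lactone on C18 in preference to the six-membered alternative. This differentiates the two primary alcohols and leaves C19–OH free.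

**Step 12**
Reactants: 24 (R)-4-[(R)-1-hydroxybut-3-en-2-yl]-4-[(S)-3-(methoxymethoxy)pentyl]dihydrofuran-2(3H)-one; 25 N-methyl-2-nitrobenzenesulfonamide
Product: 26 N-{(R)-2-[(R)-3-[(S)-3-(methoxymethoxy)pentyl]-5-oxotetrahydrofuran-3-yl]but-3-en-1-yl}-N-methyl-2-nitrobenzenesulfonamide
Conditions: PPh3, DIAD, THF, 0 °C → rt
Reagents that add atoms: none
Why: Fukuyama–Mitsunobu N-alkylation of the acidic sulfonamide at primary C19. C19 stays sp3, so C7 is never α to a carbonyl and cannot epimerise.

**Step 13**
Reactants: 26 N-{(R)-2-[(R)-3-[(S)-3-(methoxymethoxy)pentyl]-5-oxotetrahydrofuran-3-yl]but-3-en-1-yl}-N-methyl-2-nitrobenzenesulfonamide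
Product: 28 (4R,5R)-4-(hydroxymethyl)-4-[(S)-3-(methoxymethoxy)pentyl]-1-methyl-5-vinylpiperidin-2-one, via amino lactone 27 (not isolated)
Conditions: PhSH, K2CO3, DMF, rt → 50 °C
Reagents that add atoms: none
Why: Thiolate removes the nitrobenzenesulfonyl group by nucleophilic aromatic substitution. The freed secondary amine then attacks the unhindered lactone carbonyl C18 (6-exo-trig) and the ester-to-amide exchange gives ring D and releases C20–OH.

**Step 14**
Reactants: 28 (4R,5R)-4-(hydroxymethyl)-4-[(S)-3-(methoxymethoxy)pentyl]-1-methyl-5-vinylpiperidin-2-one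
Product: 29 (4R,5R)-4-[(methoxymethoxy)methyl]-4-[(S)-3-(methoxymethoxy)pentyl]-1-methyl-5-vinylpiperidin-2-one
Conditions: MOMCl, i-Pr2NEt, CH2Cl2, 0 °C → rt
Reagents that add atoms: chloromethyl methyl ether, COCCl
Why: Acetal protection of the primary C20 alcohol, giving the same protecting group on both oxygens that must survive to the end.

**Step 15**
Reactants: 30 cyclopentane-1,3-dione
Product: 31 2-bromocyclopentane-1,3-dione
Conditions: NBS, CH2Cl2, 0 °C
Reagents that add atoms: N-bromosuccinimide, O=C1CCC(=O)N1Br
Why: Electrophilic bromination of the enol at the central carbon of the 1,3-dione; this carbon becomes C11.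

**Step 16**
Reactants: 31 2-bromocyclopentane-1,3-dione
Product: 32 2-bromo-3-iodocyclopent-2-en-1-one
Conditions: PPh3, I2, Et3N, MeCN, rt → 60 °C
Reagents that add atoms: iodine, II
Why: Conversion of a cyclic 1,3-dione into its β-iodo enone through the enol oxyphosphonium salt and addition–elimination of iodide; the iodine-bearing carbon becomes C10.

**Step 17**
Reactants: 32 2-bromo-3-iodocyclopent-2-en-1-one
Product: 33 (S)-2-bromo-3-iodocyclopent-2-en-1-ol
Conditions: (R)-1-methyl-3,3-diphenyltetrahydro-1H,3H-pyrrolo[1,2-c][1,3,2]oxazaborole (the (R)-methyl CBS oxazaborolidine, 20 mol%), BH3·SMe2, THF, −20 °C; MeOH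
Reagents that add atoms: none
Why: Corey–Bakshi–Shibata reduction: the α-bromoalkenyl side acts as the large group, so the (R)-catalyst should deliver hydride to give the (S)-alcohol, which fixes C12.

**Step 18**
Reactants: 33 (S)-2-bromo-3-iodocyclopent-2-en-1-ol
Product: 34 (S)-[(2-bromo-3-iodocyclopent-2-en-1-yl)oxy](tert-butyl)dimethylsilane
Conditions: TBSCl, imidazole, DMF, rt
Reagents that add atoms: tert-butyldimethylsilyl chloride, CC(C)(C)[Si](C)(C)Cl
Why: Silylation of the allylic alcohol; the silyl ether tolerates the coupling, both enolate steps and the key step, and is removed selectively later.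

**Step 19**
Reactants: 29 (4R,5R)-4-[(methoxymethoxy)methyl]-4-[(S)-3-(methoxymethoxy)pentyl]-1-methyl-5-vinylpiperidin-2-one; 34 (S)-[(2-bromo-3-iodocyclopent-2-en-1-yl)oxy](tert-butyl)dimethylsilane
Product: 36 (4R,5R)-5-{2-[(S)-2-bromo-3-(tert-butyldimethylsilyloxy)cyclopent-1-en-1-yl]ethyl}-4-[(methoxymethoxy)methyl]-4-[(S)-3-(methoxymethoxy)pentyl]-1-methylpiperidin-2-one, via alkylborane 35 (not isolated)
Conditions: 9-BBN, THF, rt; then 34, PdCl2(dppf) (5 mol%), AsPh3, Cs2CO3, DMF/H2O, rt
Reagents that add atoms: none
Why: Anti-Markovnikov hydroboration of the only alkene, then B-alkyl Suzuki–Miyaura coupling forms C9–C10. Oxidative addition into the C–I bond at room temperature is much faster than into the neighbouring, more hindered C–Br bond, which is kept for step 21. Any C12 epimer from incomplete enantiocontrol in step 17 is now a separable diastereomer.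

**Step 20**
Reactants: 36 (4R,5R)-5-{2-[(S)-2-bromo-3-(tert-butyldimethylsilyloxy)cyclopent-1-en-1-yl]ethyl}-4-[(methoxymethoxy)methyl]-4-[(S)-3-(methoxymethoxy)pentyl]-1-methylpiperidin-2-one; 37 allyl bromide
Product: 39 (3R,4S,5R)-3-allyl-5-{2-[(S)-2-bromo-3-(tert-butyldimethylsilyloxy)cyclopent-1-en-1-yl]ethyl}-4-[(methoxymethoxy)methyl]-4-[(S)-3-(methoxymethoxy)pentyl]-1-methylpiperidin-2-one, via lithium enolate 38 (not isolated)
Conditions: LiN(i-Pr)2, THF, −78 °C; then 37, −78 → −20 °C
Reagents that add atoms: none
Why: Lactam enolate alkylation at C17, the only α-CH2, with a reactive allylic bromide. The C17 configuration need not be controlled because it is erased in step 21.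

**Step 21**
Reactants: 39 (3R,4S,5R)-3-allyl-5-{2-[(S)-2-bromo-3-(tert-butyldimethylsilyloxy)cyclopent-1-en-1-yl]ethyl}-4-[(methoxymethoxy)methyl]-4-[(S)-3-(methoxymethoxy)pentyl]-1-methylpiperidin-2-one
Product: 41 bridged tricyclic lactam (8-methyl-8-azabicyclo[4.3.1]dec-2-en-9-one fused to the silyloxycyclopentene; C17 allyl), via potassium enolate 40 (not isolated)
Conditions: KN(SiMe3)2, Pd2(dba)3 (5 mol%), P(t-Bu)3 (12 mol%), toluene, 70 °C
Reagents that add atoms: none
Why: Palladium-catalysed intramolecular α-alkenylation of an amide enolate; the closest known reaction type is the closure of bridged azabicycles from ketone and amide enolates with tethered vinyl halides. KN(SiMe3)2 converts 39 reversibly into enolate 40, zerovalent palladium bearing the bulky, electron-rich P(t-Bu)3 inserts into the C11–Br bond, the enolate replaces bromide on divalent palladium and binds through C17, and reductive elimination from the eight-membered palladacycle forms C11–C17. This closes the seven-membered ring C and completes the 8-azabicyclo[4.3.1]decene; the closure is exo with respect to the enolate double bond C17=C18, which stays outside ring C, so no bridgehead alkene is needed. The new quaternary stereocentre C17 is controlled by the C6/C7 configuration from steps 6 and 9: the two-carbon arm on C7 can bring C11 only to the enolate face cis to C8, and because C17 is planar in 40 both epimers of 39 converge. Chemoselectivity comes from the substrate: C17 carries the only acidic C–H, the product has no α-hydrogen, O-alkenylation would give a strained bridged enol ether, and a Heck insertion of the allyl alkene would have to close a nine- or ten-membered ring. The processes to outrun are β-hydride elimination of the palladium enolate towards C16 and reduction of the C11–Br bond, which a fast reductive elimination from the monophosphine complex should achieve. The ethers are inert to the base, and the C12 silyl ether cannot β-eliminate from the alkenylpalladium because that would need a cyclic allene.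

**Step 22**
Reactants: 41 bridged lactam (C12 silyl ether)
Product: 42 bridged lactam, C12 allylic alcohol
Conditions: Bu4NF, THF, rt
Reagents that add atoms: none
Why: Fluoride cleavage of the silyl ether; the methoxymethyl ethers and the lactam are unaffected.

**Step 23**
Reactants: 42 bridged lactam, C12 allylic alcohol
Product: 43 bridged lactam, C12 allylic acetate
Conditions: Ac2O, pyridine, DMAP (cat.), CH2Cl2, rt
Reagents that add atoms: acetic anhydride, CC(=O)OC(C)=O
Why: Acylation of the secondary allylic alcohol with retention at C12 gives the leaving group for the ene cyclisation.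

**Step 24**
Reactants: 43 bridged lactam, C12 allylic acetate
Product: 44 tetracyclic lactam with exocyclic methylene C15=C21
Conditions: Pd(PPh3)4 (10 mol%), AcOH, 75 °C
Reagents that add atoms: none
Why: Intramolecular palladium-ene reaction: zerovalent palladium ionises the acetate with inversion, the allyl alkene inserts into the allylpalladium on the metal-bearing face to form C12–C15 (five-membered ring B, exo closure at C15), and β-hydride elimination gives the exocyclic methylene. The new bond is therefore anti to the former C–O bond, which sets C12 as in the target while the tetrasubstituted alkene stays at C10=C11.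

**Step 25**
Reactants: 44 tetracyclic lactam with exocyclic methylene C15=C21
Product: 46 tetracyclic lactam with C21 hydroxymethyl group, via alkylborane 45 (not isolated)
Conditions: 9-BBN, THF, rt → 40 °C; then NaOH, H2O2, 0 °C → rt
Reagents that add atoms: hydrogen peroxide, OO
Why: Hydroboration–oxidation of the 1,1-disubstituted alkene; the tetrasubstituted alkene and the lactam do not react. The borane should approach the face of ring B that carries H12 and C18, away from C13 and the substituents of C6, delivering hydrogen to C15 on that face and leaving C21 on the crowded face as in the target.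

**Step 26**
Reactants: 46 tetracyclic lactam with C21 hydroxymethyl group
Product: 47 tetracyclic N-methyl amine, bis(methoxymethyl) ether
Conditions: LiAlH4, THF, reflux
Reagents that add atoms: none
Why: Hydride reduction of the tertiary lactam to the amine turns C18 into the N-CH2 group; acetals and the alkene are inert.

**Step 27**
Reactants: 47 tetracyclic N-methyl amine, bis(methoxymethyl) ether
Product: 48 target amino triol CNP0221997.1
Conditions: HCl, MeOH, 45 °C; then aq. NaHCO3
Reagents that add atoms: none
Why: Acid-catalysed acetal exchange removes both methoxymethyl groups; the protonated amine and the tetrasubstituted alkene are stable under these conditions.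

## Compound list

1 | (S)-1,2-epoxybutane | CC[C@H]1CO1 | starting material
2 | (S)-hex-5-en-3-ol | CC[C@H](O)CC=C | intermediate
3 | (S)-4-(methoxymethoxy)hex-1-ene | CC[C@H](OCOC)CC=C | intermediate
4 | 3-[(S)-2-(methoxymethoxy)butyl]-1,2,4-trioxolane (ozonide, epimers at the ring carbon) | CC[C@H](OCOC)CC1OCOO1 | intermediate
5 | (S)-3-(methoxymethoxy)pentan-1-ol | CC[C@H](OCOC)CCO | intermediate
6 | (S)-1-iodo-3-(methoxymethoxy)pentane | CC[C@H](OCOC)CCI | intermediate
7 | but-3-enoic acid | C=CCC(=O)O | starting material
8 | (S)-4-benzyloxazolidin-2-one | O=C1N[C@@H](Cc2ccccc2)CO1 | starting material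
9 | but-3-enoic pivalic anhydride | C=CCC(=O)OC(=O)C(C)(C)C | intermediate
10 | lithium (S)-4-benzyl-2-oxooxazolidin-3-ide | [Li+].O=C1OC[C@H](Cc2ccccc2)[N-]1 | intermediate
11 | (S)-4-benzyl-3-(but-3-enoyl)oxazolidin-2-one | C=CCC(=O)N1[C@@H](Cc2ccccc2)COC1=O | intermediate
12 | tert-butyl bromoacetate | BrCC(=O)OC(C)(C)C | starting material
13 | sodium (Z)-enolate of 11 | [Na+].[O-]/C(=C\C=C)N1[C@@H](Cc2ccccc2)COC1=O | intermediate
14 | tert-butyl (S)-3-[(S)-4-benzyl-2-oxooxazolidine-3-carbonyl]pent-4-enoate | O=C1OC[C@H](Cc2ccccc2)N1C(=O)[C@H](C=C)CC(=O)OC(C)(C)C | intermediate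
15 | tert-butyl (S)-3-(hydroxymethyl)pent-4-enoate | OC[C@H](C=C)CC(=O)OC(C)(C)C | intermediate
16 | (S)-4-vinyldihydrofuran-2(3H)-one | O=C1C[C@H](CO1)C=C | intermediate
17 | lithium enolate of 16 | [Li+].[O-]C1=C[C@H](CO1)C=C | intermediate
18 | (3R,4R)-3-[(S)-3-(methoxymethoxy)pentyl]-4-vinyldihydrofuran-2(3H)-one (trans isomer shown) | CC[C@H](OCOC)CC[C@@H]1[C@@H](C=C)COC1=O | intermediate
19 | allyl bromoacetate | BrCC(=O)OCC=C | starting material
20 | lithium enolate of 18 | [Li+].CC[C@H](OCOC)CCC1=C([O-])OC[C@@H]1C=C | intermediate
21 | allyl 2-[(3R,4R)-3-[(S)-3-(methoxymethoxy)pentyl]-2-oxo-4-vinyltetrahydrofuran-3-yl]acetate | CC[C@H](OCOC)CC[C@@]1(CC(=O)OCC=C)[C@@H](C=C)COC1=O | intermediate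
22 | potassium 2-[(3R,4R)-3-[(S)-3-(methoxymethoxy)pentyl]-2-oxo-4-vinyltetrahydrofuran-3-yl]acetate | [K+].CC[C@H](OCOC)CC[C@@]1(CC([O-])=O)[C@@H](C=C)COC1=O | intermediate
23 | (3R,6S)-3-(hydroxymethyl)-3-[(R)-1-hydroxybut-3-en-2-yl]-6-(methoxymethoxy)octanoic acid | CC[C@H](OCOC)CC[C@@](CO)(CC(=O)O)[C@@H](C=C)CO | intermediate
24 | (R)-4-[(R)-1-hydroxybut-3-en-2-yl]-4-[(S)-3-(methoxymethoxy)pentyl]dihydrofuran-2(3H)-one | CC[C@H](OCOC)CC[C@@]1(CC(=O)OC1)[C@@H](C=C)CO | intermediate
25 | N-methyl-2-nitrobenzenesulfonamide | CNS(=O)(=O)c1ccccc1[N+](=O)[O-] | starting material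
26 | N-{(R)-2-[(R)-3-[(S)-3-(methoxymethoxy)pentyl]-5-oxotetrahydrofuran-3-yl]but-3-en-1-yl}-N-methyl-2-nitrobenzenesulfonamide | CC[C@H](OCOC)CC[C@@]1(CC(=O)OC1)[C@@H](C=C)CN(C)S(=O)(=O)c2ccccc2[N+](=O)[O-] | intermediate
27 | (R)-4-[(R)-1-(methylamino)but-3-en-2-yl]-4-[(S)-3-(methoxymethoxy)pentyl]dihydrofuran-2(3H)-one | CC[C@H](OCOC)CC[C@@]1(CC(=O)OC1)[C@@H](C=C)CNC | intermediate
28 | (4R,5R)-4-(hydroxymethyl)-4-[(S)-3-(methoxymethoxy)pentyl]-1-methyl-5-vinylpiperidin-2-one | CC[C@H](OCOC)CC[C@]1(CO)[C@@H](C=C)CN(C)C(=O)C1 | intermediate
29 | (4R,5R)-4-[(methoxymethoxy)methyl]-4-[(S)-3-(methoxymethoxy)pentyl]-1-methyl-5-vinylpiperidin-2-one | CC[C@H](OCOC)CC[C@]1(COCOC)[C@@H](C=C)CN(C)C(=O)C1 | intermediate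
30 | cyclopentane-1,3-dione | O=C1CCC(=O)C1 | starting material
31 | 2-bromocyclopentane-1,3-dione | O=C1CCC(=O)C1Br | intermediate
32 | 2-bromo-3-iodocyclopent-2-en-1-one | O=C1CCC(I)=C1Br | intermediate
33 | (S)-2-bromo-3-iodocyclopent-2-en-1-ol | IC1=C(Br)[C@@H](O)CC1 | intermediate
34 | (S)-[(2-bromo-3-iodocyclopent-2-en-1-yl)oxy](tert-butyl)dimethylsilane | IC1=C(Br)[C@@H](O[Si](C)(C)C(C)(C)C)CC1 | intermediate
35 | B-alkyl-9-borabicyclo[3.3.1]nonane from 29 (boron on C9) | CC[C@H](OCOC)CC[C@]1(COCOC)[C@@H](CCB2C3CCCC2CCC3)CN(C)C(=O)C1 | intermediate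
36 | (4R,5R)-5-{2-[(S)-2-bromo-3-(tert-butyldimethylsilyloxy)cyclopent-1-en-1-yl]ethyl}-4-[(methoxymethoxy)methyl]-4-[(S)-3-(methoxymethoxy)pentyl]-1-methylpiperidin-2-one | CC[C@H](OCOC)CC[C@]1(COCOC)[C@@H](CCC2=C(Br)[C@@H](O[Si](C)(C)C(C)(C)C)CC2)CN(C)C(=O)C1 | intermediate
37 | allyl bromide | C=CCBr | starting material
38 | lithium enolate of 36 | [Li+].CC[C@H](OCOC)CC[C@]1(COCOC)[C@@H](CCC2=C(Br)[C@@H](O[Si](C)(C)C(C)(C)C)CC2)CN(C)C([O-])=C1 | intermediate
39 | (3R,4S,5R)-3-allyl-5-{2-[(S)-2-bromo-3-(tert-butyldimethylsilyloxy)cyclopent-1-en-1-yl]ethyl}-4-[(methoxymethoxy)methyl]-4-[(S)-3-(methoxymethoxy)pentyl]-1-methylpiperidin-2-one (one C17 epimer shown) | CC[C@H](OCOC)CC[C@]1(COCOC)[C@@H](CCC3=C(Br)[C@@H](O[Si](C)(C)C(C)(C)C)CC3)CN(C)C(=O)[C@@H]1CC=C | intermediate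
40 | potassium enolate of 39 | [K+].CC[C@H](OCOC)CC[C@]1(COCOC)[C@@H](CCC2=C(Br)[C@@H](O[Si](C)(C)C(C)(C)C)CC2)CN(C)C([O-])=C1CC=C | intermediate
41 | bridged lactam: 8-methyl-8-azabicyclo[4.3.1]dec-2-en-9-one fused at C10=C11 to the (S)-silyloxycyclopentene, C17 allyl, C6 bearing CH2OMOM and the (S)-3-(methoxymethoxy)pentyl chain; C6, C7 and C17 as in 48 | CC[C@H](OCOC)CC[C@]1(COCOC)[C@H]2CCC3=C([C@@H](O[Si](C)(C)C(C)(C)C)CC3)[C@]1(CC=C)C(=O)N(C)C2 | intermediate
42 | C12 allylic alcohol of 41 | CC[C@H](OCOC)CC[C@]1(COCOC)[C@H]2CCC3=C([C@@H](O)CC3)[C@]1(CC=C)C(=O)N(C)C2 | intermediate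
43 | C12 allylic acetate of 41 | CC[C@H](OCOC)CC[C@]1(COCOC)[C@H]2CCC3=C([C@@H](OC(C)=O)CC3)[C@]1(CC=C)C(=O)N(C)C2 | intermediate
44 | tetracyclic lactam, rings A–D, exocyclic methylene at C15 | CC[C@H](OCOC)CC[C@]1(COCOC)[C@H]2CCC3=C4[C@@H](CC3)C(=C)C[C@]41C(=O)N(C)C2 | intermediate
45 | B-alkyl-9-borabicyclo[3.3.1]nonane from 44 (boron on C21) | CC[C@H](OCOC)CC[C@]1(COCOC)[C@H]2CCC3=C4[C@@H](CC3)[C@@H](CB5C6CCCC5CCC6)C[C@]41C(=O)N(C)C2 | intermediate
46 | tetracyclic lactam with C21 hydroxymethyl group | CC[C@H](OCOC)CC[C@]1(COCOC)[C@H]2CCC3=C4[C@@H](CC3)[C@@H](CO)C[C@]41C(=O)N(C)C2 | intermediate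
47 | tetracyclic N-methyl amine, bis(methoxymethyl) ether | CC[C@H](OCOC)CC[C@]1(COCOC)[C@H]2CCC3=C4[C@@H](CC3)[C@@H](CO)C[C@]41CN(C)C2 | intermediate
48 | CNP0221997.1 | CC[C@H](O)CC[C@]1(CO)[C@H]2CCC3=C4[C@@H](CC3)[C@@H](CO)C[C@]41CN(C)C2 | target

## Step count and least certain steps

Total: 27 steps. Longest linear sequence: 20 steps (steps 1–4, 8–14 and 19–27); steps 5–7 and 15–18 are side branches.

**Step 21 (key step).** The tertiary C17–H, flanked by quaternary C6, may enolise slowly. The reductive elimination that creates two adjacent quaternary centres may also be slow, letting β-hydride elimination towards C16 or reduction of the C–Br bond take over. The fallback changes the order of bond formation. Lactam 36, which has a less hindered secondary enolate carbon and no side-chain β-hydrogen, is cyclised under the same type of catalysis to the allyl-free bridged lactam F1. F1 is then deprotonated at the bridgehead (the [4.3.1] framework is large enough for a bridgehead enolate) and alkylated with allyl iodide, which returns to the route at 41.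

**Step 24.** Insertion of the alkene into the allylpalladium may fail because the tether sits on the central carbon of the allyl unit. The complex would then lose a proton to give a ring A diene, or the exocyclic alkene would migrate into conjugation. The fallback is an allyl–alkenyl cross-coupling with the same stereochemical course (inversion at C12) and sets out from 41. The allyl group of 41 is oxidised (PdCl2, CuCl, O2, DMF/H2O) to the methyl ketone F2, and KN(SiMe3)2 with PhNTf2 gives the enol triflate F3 on the methyl side. B2pin2, PdCl2(dppf) and KOAc convert it into the alkenyl pinacol boronate F4. Buffered Bu4NF then gives the allylic alcohol F5 and Ac2O the allylic acetate F6. Pd(PPh3)4 with K3PO4 in THF/H2O couples the allyl and alkenyl termini, which returns to the route at 44.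

**Step 19.** Chemoselectivity between the adjacent C–I and C–Br bonds may be lost, or iodide 32 may be hard to obtain cleanly in step 16. The fallback functionalises ring A after the coupling and sets out from 29. Alkylborane 35, made from 29 as before, is coupled with 3-iodocyclopent-2-en-1-one F7 (from 30 with PPh3, I2 and Et3N) to give the coupled cyclopentenone F8. Br2 followed by Et3N gives the 2-bromo enone F9, and Corey–Bakshi–Shibata reduction with the (R)-catalyst gives the (S)-allylic alcohol F10. TBSCl and imidazole then return to the route at 36.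

**Step 12.** Substitution at the β-branched primary carbon C19 may be slow under Mitsunobu conditions, leading to recovered alcohol or elimination. The fallback uses azide displacement and late N-methylation and sets out from 24. MsCl and Et3N convert 24 into the mesylate F11, and NaN3 in DMF gives the azide F12. PMe3 and water reduce the azide, and the primary amine opens the lactone to the N–H lactam alcohol F13. MOMCl and i-Pr2NEt give the N–H lactam bis(methoxymethyl) ether F14, and NaH with MeI methylates nitrogen, which returns to the route at 29.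

## Further compounds

F1 | step 21 | bridged lactam lacking the C17 allyl group (C17–H bridgehead) | CC[C@H](OCOC)CC[C@]1(COCOC)[C@H]2CCC3=C([C@@H](O[Si](C)(C)C(C)(C)C)CC3)[C@@H]1C(=O)N(C)C2
F2 | step 24 | methyl ketone from Wacker oxidation of 41 | CC[C@H](OCOC)CC[C@]1(COCOC)[C@H]2CCC3=C([C@@H](O[Si](C)(C)C(C)(C)C)CC3)[C@]1(CC(C)=O)C(=O)N(C)C2
F3 | step 24 | enol triflate of F2 | CC[C@H](OCOC)CC[C@]1(COCOC)[C@H]2CCC3=C([C@@H](O[Si](C)(C)C(C)(C)C)CC3)[C@]1(CC(=C)OS(=O)(=O)C(F)(F)F)C(=O)N(C)C2
F4 | step 24 | alkenyl pinacol boronate | CC[C@H](OCOC)CC[C@]1(COCOC)[C@H]2CCC3=C([C@@H](O[Si](C)(C)C(C)(C)C)CC3)[C@]1(CC(=C)B4OC(C)(C)C(C)(C)O4)C(=O)N(C)C2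
F5 | step 24 | allylic alcohol of F4 | CC[C@H](OCOC)CC[C@]1(COCOC)[C@H]2CCC3=C([C@@H](O)CC3)[C@]1(CC(=C)B4OC(C)(C)C(C)(C)O4)C(=O)N(C)C2
F6 | step 24 | allylic acetate of F4 | CC[C@H](OCOC)CC[C@]1(COCOC)[C@H]2CCC3=C([C@@H](OC(C)=O)CC3)[C@]1(CC(=C)B4OC(C)(C)C(C)(C)O4)C(=O)N(C)C2
F7 | step 19 | 3-iodocyclopent-2-en-1-one | O=C1CCC(I)=C1
F8 | step 19 | coupled cyclopentenone | CC[C@H](OCOC)CC[C@]1(COCOC)[C@@H](CCC2=CC(=O)CC2)CN(C)C(=O)C1
F9 | step 19 | 2-bromo enone | CC[C@H](OCOC)CC[C@]1(COCOC)[C@@H](CCC2=C(Br)C(=O)CC2)CN(C)C(=O)C1
F10 | step 19 | (S)-allylic alcohol | CC[C@H](OCOC)CC[C@]1(COCOC)[C@@H](CCC2=C(Br)[C@@H](O)CC2)CN(C)C(=O)C1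
F11 | step 12 | mesylate of 24 | CC[C@H](OCOC)CC[C@@]1(CC(=O)OC1)[C@@H](C=C)COS(C)(=O)=O
F12 | step 12 | azide | CC[C@H](OCOC)CC[C@@]1(CC(=O)OC1)[C@@H](C=C)CN=[N+]=[N-]
F13 | step 12 | N–H lactam alcohol | CC[C@H](OCOC)CC[C@]1(CO)[C@@H](C=C)CNC(=O)C1
F14 | step 12 | N–H lactam bis(methoxymethyl) ether | CC[C@H](OCOC)CC[C@]1(COCOC)[C@@H](C=C)CNC(=O)C1
A1 | alternative 1 | lactone-bridged bicyclo[3.3.0]octenone from the Pauson–Khand reaction | N#CCCCC1=C2[C@@H](CC1=O)[C@H]3COC(=O)[C@]2(COCc4ccccc4)C3
A2 | alternative 2 | ring-contracted C15 methyl ester from the Wolff rearrangement | CC[C@H](O[Si](C)(C)C(C)(C)C)CC[C@]1(CO[Si](C)(C)C(C)(C)C)[C@H]2CCC3=C4[C@@H](CC3)[C@@H](C(=O)OC)C[C@]41CN(C(=O)OC)C2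
A3 | alternative 3 | tricyclic cycloheptadienone from photocycloaddition and cyclobutene opening | C1C(=O)C=CC2=C3[C@@H](CC2)[C@@H](CO[Si](C)(C)C(C)(C)C)C[C@]31COCc4ccccc4
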